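**Assumption (one line):** genipin and tert‑butyl(4‑ethynylphenoxy)dimethylsilane are taken as commercial; iridoid numbering is used (C1 acetal, O2, C3=C4, C5, C6, C7, C8, C9; C10 on C8, C11 on C4), with β meaning the face of H‑5/H‑9.

## Retrosynthetic overview

1. Target 14 ⇐ global desilylation of 13 ⇐ C10–O ester bond from carboxylate displacement on iodohydrin 9 by Z‑acid 12 (aryl alkyne → propiolic acid → Lindlar).
2. 9 ⇐ C11 silylation and C1 lactol acylation of 7 ⇐ DIBAL on iodocarbonate 6 (CO2Me → CH2OH and carbonate cleavage in one operation).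
3. 6 ⇐ iodocarbonation of exocyclic alkene 5: the C1 O‑Boc group delivers the C8–O bond intramolecularly to the hindered α‑face; iodide masks C10.
4. 5 ⇐ key step: [2,3]‑sigmatropic rearrangement of the allylic selenoxide from 3 (C10–Se → C7β–O, alkene moves to C8=C10) ⇐ genipin 1.
5. Ring order: the cis‑fused cyclopenta[c]pyran (C1, C5, C9 stereocentres) is bought intact in genipin; the only ring formed is the temporary cyclic carbonate (step 5), opened in step 6.

## Forward route

**Step 1**
Reactants: 1, genipin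
Product: 2, 10‑deoxy‑10‑(phenylselanyl)genipin (C1 β‑OH lactol retained)
Conditions: N‑(phenylseleno)phthalimide, n‑Bu3P, THF, −20 → 0 °C
Reagents that add atoms: N‑(phenylseleno)phthalimide, O=C1c2ccccc2C(=O)N1[Se]c1ccccc1
Why: Grieco–Nicolaou alcohol→selenide reaction (alkoxyphosphonium, SN2 by PhSe⁻); the primary allylic C10‑OH reacts much faster than the hindered lactol OH.

**Step 2**
Reactants: 2
Product: 3, 1‑O‑Boc carbonate of 2
Conditions: Boc2O, DMAP (cat.), Et3N, CH2Cl2, 0 °C → rt
Reagents that add atoms: di‑tert‑butyl dicarbonate, CC(C)(C)OC(=O)OC(=O)OC(C)(C)C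
Why: O‑acylation of the only free OH gives the lactol tert‑butyl carbonate; its anomeric configuration does not matter because the lactol is regenerated in step 6.

**Step 3 (key step)**
Reactants: 3
Product: 4, 7β‑hydroxy‑8(10)‑methylidene compound (1‑O‑Boc, C4‑CO2Me)
Conditions: mCPBA (1.05 equiv), CH2Cl2, −78 °C; then i‑Pr2NH, −78 °C → rt
Reagents that add atoms: mCPBA, OOC(=O)c1cccc(Cl)c1
Why: Selenide oxidation then allyl selenoxide→selenenate [2,3]‑sigmatropic rearrangement (no β‑H, so no syn‑elimination); oxygen is delivered suprafacially to C7 on the convex β‑face because the α‑face is blocked by C1 and its carbonate, setting 7β‑OH.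

**Step 4**
Reactants: 4
Product: 5, 7β‑O‑TES ether of 4
Conditions: TESCl, imidazole, DMAP (cat.), CH2Cl2, 0 °C
Reagents that add atoms: chlorotriethylsilane, CC[Si](Cl)(CC)CC
Why: Standard silylation of the single free secondary alcohol, so that only the lactol can be acylated in step 8.

**Step 5**
Reactants: 5
Product: 6, cyclic iodocarbonate: O1–C(=O)–O8 six‑membered carbonate, 8α‑O, 8β‑CH2I, 7β‑OTES, C4‑CO2Me
Conditions: IBr, PhMe/CH2Cl2, −78 °C
Reagents that add atoms: iodine monobromide, IBr
Why: Bartlett–Smith iodocarbonation (6‑exo, Markovnikov, loss of t‑Bu): iodonium forms on the open β‑face and the C1‑tethered carbonate carbonyl attacks C8 anti, from the α‑face, setting 8α‑O/10β; the C3=C4 acrylate is too electron‑poor to react.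

**Step 6**
Reactants: 6
Product: 7, lactol triol iodide: 1β‑OH lactol, 11‑OH, 8α‑OH, 10‑iodo, 7β‑OTES
Conditions: DIBAL‑H (excess), CH2Cl2, −78 → −40 °C; Rochelle salt work‑up
Reagents that add atoms: none
Why: Hydride reduction of the vinylogous carbonate ester to the C11 allylic alcohol and reductive cleavage of the cyclic carbonate; the lactol is held as its aluminium lactolate at low temperature and the neopentyl‑type iodide is inert.

**Step 7**
Reactants: 7
Product: 8, 11‑O‑TBS ether of 7
Conditions: TBSCl (1.1 equiv), imidazole, DMF, −20 → 0 °C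
Reagents that add atoms: tert‑butyldimethylsilyl chloride, CC(C)(C)[Si](C)(C)Cl
Why: Selective silylation of the primary allylic OH over the lactol and tertiary OH, as in 10‑O‑silylation of genipin.

**Step 8**
Reactants: 8
Product: 9, 1β‑O‑isovaleryl ester of 8 (iodohydrin retained)
Conditions: isovaleric anhydride, Et3N, DMAP (cat.), CH2Cl2, 0 °C
Reagents that add atoms: isovaleric anhydride, CC(C)CC(=O)OC(=O)CC(C)C
Why: DMAP‑catalysed acylation of the lactol, which reacts as the equatorial β‑anomer (H‑1/H‑9 trans) as in genipin‑type lactols; the tertiary 8‑OH does not acylate.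

**Step 9**
Reactants: 10, tert‑butyl(4‑ethynylphenoxy)dimethylsilane
Product: 11, 3‑[4‑(tert‑butyldimethylsilyloxy)phenyl]prop‑2‑ynoic acid
Conditions: n‑BuLi, THF, −78 °C; CO2; aq. NaHSO4
Reagents that add atoms: carbon dioxide, O=C=O
Why: Carboxylation of the lithium acetylide.

**Step 10**
Reactants: 11
Product: 12, (Z)‑3‑[4‑(tert‑butyldimethylsilyloxy)phenyl]prop‑2‑enoic acid
Conditions: H2 (1 atm), Lindlar catalyst, quinoline, EtOAc, rt
Reagents that add atoms: none
Why: Lindlar syn‑semihydrogenation of the arylpropiolic acid gives the Z‑cinnamic acid.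

**Step 11**
Reactants: 9 and 12
Product: 13, fully protected luzonoid D (10‑O‑(Z)‑4‑TBSO‑cinnamoyl, 8α‑OH, 7β‑OTES, 11‑OTBS, 1β‑O‑isovaleryl)
Conditions: 12 (4 equiv), Cs2CO3 (1.5 equiv), DMF, 50 °C, dark
Reagents that add atoms: none
Why: Caesium carboxylate O‑alkylation at the primary C10 (direct SN2 or via the transient 8α,10‑epoxide, opened at CH2), so C8 is untouched and the Z‑acyl group is never activated; excess acid protonates the C8 alkoxide before it can take the C1 acyl group.

**Step 12**
Reactants: 13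
Product: 14, luzonoid D
Conditions: HF·pyridine, pyridine, THF, 0 °C → rt
Reagents that add atoms: none
Why: Buffered fluoride desilylation removes the TES, primary TBS and aryl TBS groups without acyl migration or Z→E isomerisation.

## Compound list

1 | genipin, methyl (1R,4aS,7aS)-1-hydroxy-7-(hydroxymethyl)-1,4a,5,7a-tetrahydrocyclopenta[c]pyran-4-carboxylate | O[C@@H]1OC=C(C(=O)OC)[C@H]2CC=C(CO)[C@@H]12 | starting material
2 | 10‑deoxy‑10‑(phenylselanyl)genipin | O[C@@H]1OC=C(C(=O)OC)[C@H]2CC=C(C[Se]c3ccccc3)[C@@H]12 | intermediate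
3 | 1β‑O‑Boc‑10‑deoxy‑10‑(phenylselanyl)genipin | CC(C)(C)OC(=O)O[C@@H]1OC=C(C(=O)OC)[C@H]2CC=C(C[Se]c3ccccc3)[C@@H]12 | intermediate
4 | methyl 1β‑(Boc‑oxy)‑7β‑hydroxy‑8‑methylidene iridoid ester (7S) | CC(C)(C)OC(=O)O[C@@H]1OC=C(C(=O)OC)[C@H]2C[C@H](O)C(=C)[C@@H]12 | intermediate
5 | 7β‑O‑triethylsilyl ether of 4 | CC(C)(C)OC(=O)O[C@@H]1OC=C(C(=O)OC)[C@H]2C[C@H](O[Si](CC)(CC)CC)C(=C)[C@@H]12 | intermediate
6 | cyclic 1‑O,8α‑O‑carbonate, 8β‑iodomethyl, 7β‑OTES, methyl ester | O=C3O[C@@H]1OC=C(C(=O)OC)[C@H]2C[C@H](O[Si](CC)(CC)CC)[C@](O3)(CI)[C@@H]12 | intermediate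
7 | 1β‑lactol, 4‑hydroxymethyl, 8α‑hydroxy‑8β‑iodomethyl, 7β‑OTES | O[C@@H]1OC=C(CO)[C@H]2C[C@H](O[Si](CC)(CC)CC)[C@](O)(CI)[C@@H]12 | intermediate
8 | 11‑O‑TBS ether of 7 | O[C@@H]1OC=C(CO[Si](C)(C)C(C)(C)C)[C@H]2C[C@H](O[Si](CC)(CC)CC)[C@](O)(CI)[C@@H]12 | intermediate
9 | 1β‑O‑isovaleryl ester of 8 | CC(C)CC(=O)O[C@@H]1OC=C(CO[Si](C)(C)C(C)(C)C)[C@H]2C[C@H](O[Si](CC)(CC)CC)[C@](O)(CI)[C@@H]12 | intermediate
10 | tert‑butyl(4‑ethynylphenoxy)dimethylsilane | C#Cc1ccc(O[Si](C)(C)C(C)(C)C)cc1 | starting material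
11 | 3‑[4‑(tert‑butyldimethylsilyloxy)phenyl]prop‑2‑ynoic acid | OC(=O)C#Cc1ccc(O[Si](C)(C)C(C)(C)C)cc1 | intermediate
12 | (Z)‑3‑[4‑(tert‑butyldimethylsilyloxy)phenyl]prop‑2‑enoic acid | OC(=O)/C=C\c1ccc(O[Si](C)(C)C(C)(C)C)cc1 | intermediate
13 | 7‑O‑TES, 11‑O‑TBS, 4′‑O‑TBS luzonoid D | CC(C)CC(=O)O[C@@H]1OC=C(CO[Si](C)(C)C(C)(C)C)[C@H]2C[C@H](O[Si](CC)(CC)CC)[C@](O)(COC(=O)/C=C\c3ccc(O[Si](C)(C)C(C)(C)C)cc3)[C@@H]12 | intermediate
14 | luzonoid D | CC(C)CC(=O)O[C@@H]1OC=C(CO)[C@H]2C[C@H](O)[C@](O)(COC(=O)/C=C\c3ccc(O)cc3)[C@@H]12 | target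

## Summary

Total steps: 12. Longest linear sequence: 10 (steps 1–8, 11, 12 from genipin).

Stereocentres: C5 and C9 come from genipin; C1 is the genipin lactol centre, re‑set as the β‑ester in step 8; C7 is set in step 3; C8 is set in step 5; the Z‑alkene is set in step 10.

Three steps most likely to fail, each with a fallback:

1. **Step 6** (one‑pot ester reduction and carbonate cleavage; the lactolate may over‑reduce and the non‑conjugated aglycone 7 is fragile). Fallback: take C11 to the aldehyde early (bis‑silylate genipin, DIBAL, MnO2), keep the conjugated enal to the end, cleave the carbonate hydrolytically and finish with a Luche reduction of the C11 aldehyde.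
2. **Step 11** (slow displacement next to a quaternary centre; possible C1→O8 acyl transfer or Z→E drift). Fallback: alkylate with the caesium salt of propiolic acid 11, which has no isomerisable alkene, and form the Z‑alkene afterwards by Lindlar semihydrogenation on the full skeleton.
3. **Step 5** (Boc loss or poor cyclisation). Fallback: omit the TES group, epoxidise the exocyclic alkene on the β‑face under direction of the free 7β‑OH (VO(acac)2/TBHP), and let the C1 Boc carbonate open the epoxide at C8 with inversion (BF3·OEt2); this gives the same carbonate with C10–OH in place of C10–I.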